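**Plan**
- Retrosynthesis: after removal of eight O-methyl groups, the dihydrofuran on C-1/C-2 of the central benzene ring C is cut at C-2''–C-3'' (carbene C–H insertion into a 4-methoxybenzyl ether), and the dihydrofuran on C-4/C-5 at O–C-2' and C-5–C-2' (C-5 ketone, one-carbon homologation, aryl Grignard, acid closure).
- Ring C is then opened across four bonds (C-1–C-11a, C-1–C-2, C-3–C-4, C-4–C-4a) to a benzo-fused cycloheptenyl diazomethyl ketone and triisopropylsilyloxyacetylene. This works because ring C is a resorcinol: its two meta oxygens (C-2, C-4) flank its only C–H (C-3) and its C-4a–C-11a edge is shared with the seven-membered ring, which is the pattern a cycloalkenyl ketene and an oxyacetylene assemble.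
- The cycloheptene comes from ring-closing metathesis of an allyl arene onto a 2-substituted enone, the enone from a methyl ketone through its enol triflate, and the diarylmethine from a rhodium-catalysed 1,4-arylation of an enone built on 2-bromo-4,6-dimethoxybenzaldehyde (ring D).
- Forward order of rings: ring D (bought), seven-membered ring, ring C, dihydrofuran on C-4/C-5, dihydrofuran on C-1/C-2, then demethylation.
- Stereochemistry: C-10 from the (S)-binap rhodium catalyst; C-5 by equilibration of an aldehyde trans to the C-10 aryl group; both aryl-bearing O–CH centres by thermodynamic trans closure or epimerisation; C-3'' from a chiral dirhodium carboxylate.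

Key step: step 9

Remark on locants: the tricycle is numbered as 10,11-dihydro-5H-dibenzo[a,d][7]annulene and these locants are kept after the furans are fused. Ring C is C-1 to C-4 with C-4a and C-11a; C-5 lies between the two benzene rings; ring D is C-5a to C-9a with OMe on C-7 and C-9; C-10 carries the 2,4-dimethoxyphenyl group; C-11 is CH2. The first dihydrofuran is O–C-2'–C-3' with C-3' = C-5; the second is O–C-2''–C-3'' with C-3'' on C-1.

Assumption: triisopropylsilyloxyacetylene is not treated as a catalogue chemical and is made in step 8; the two aryl Grignard reagents are bought as THF solutions.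

**Route**

Step 1
Reactants: 1 2-bromo-4,6-dimethoxybenzaldehyde; 2 allylboronic acid pinacol ester
Product: 3 2-allyl-4,6-dimethoxybenzaldehyde
Conditions: Pd(PPh3)4 (5 mol %), CsF, THF, 70 °C
Reagents that add atoms: none
Why: Suzuki–Miyaura allylation of an aryl bromide activated by the ortho formyl group, with fluoride activation of the boronate keeping the medium mild enough that the allyl double bond should not migrate.

Step 2
Reactants: 3 2-allyl-4,6-dimethoxybenzaldehyde; 4 1-(triphenylphosphoranylidene)propan-2-one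
Product: 5 (E)-4-(2-allyl-4,6-dimethoxyphenyl)but-3-en-2-one
Conditions: toluene, 110 °C
Reagents that add atoms: none
Why: Wittig olefination with a ketone-stabilised ylide, which is E-selective and should take the hindered 2,6-disubstituted aldehyde on heating.

Step 3
Reactants: 5 (E)-4-(2-allyl-4,6-dimethoxyphenyl)but-3-en-2-one; 6 2,4-dimethoxyphenylboronic acid
Product: 7 (R)-4-(2-allyl-4,6-dimethoxyphenyl)-4-(2,4-dimethoxyphenyl)butan-2-one
Conditions: [Rh(OH)((S)-binap)]2 (3 mol %), 6 (2.5 equiv), dioxane/H2O 10:1, 50 °C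
Reagents that add atoms: none
Why: Hayashi–Miyaura asymmetric 1,4-addition, in which the (S)-binap rhodium aryl is expected by the usual model to add to the 2-si face of the E-enone, which corresponds to R at the new diarylmethine centre (the sense must be confirmed on this hindered substrate and the antipodal ligand used if it proves opposite).

Step 4
Reactants: 7 (R)-4-(2-allyl-4,6-dimethoxyphenyl)-4-(2,4-dimethoxyphenyl)butan-2-one
Product: 8 (R)-4-(2-allyl-4,6-dimethoxyphenyl)-4-(2,4-dimethoxyphenyl)but-1-en-2-yl trifluoromethanesulfonate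
Conditions: KHMDS, THF, −78 °C; then PhNTf2, −78 → 0 °C
Reagents that add atoms: N-phenylbis(trifluoromethanesulfonimide), O=S(=O)(N(c1ccccc1)S(=O)(=O)C(F)(F)F)C(F)(F)F
Why: kinetic enolisation at the unhindered methyl group followed by O-triflation (enol triflate formation), the stereocentre being β to the carbonyl and therefore untouched.

Step 5
Reactants: 8 the enol triflate; 9 tributyl(1-ethoxyvinyl)stannane
Product: 11 (R)-3-[2-(2-allyl-4,6-dimethoxyphenyl)-2-(2,4-dimethoxyphenyl)ethyl]but-3-en-2-one, via ethoxydiene 10 (not isolated)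
Conditions: Pd(PPh3)4 (5 mol %), LiCl, THF, 65 °C; then 1 M HCl, 23 °C
Reagents that add atoms: water, O
Why: Stille coupling of a vinyl triflate with an acetyl anion equivalent, then hydrolysis of the enol ether, gives the 2-substituted enone without touching the allyl group.

Step 6
Reactants: 11 the 3-substituted but-3-en-2-one
Product: 12 1-[(5R)-5-(2,4-dimethoxyphenyl)-2,4-dimethoxy-6,9-dihydro-5H-benzo[7]annulen-7-yl]ethan-1-one
Conditions: second-generation Hoveyda–Grubbs catalyst RuCl2(H2IMes)(=CH-C6H4-2-OiPr) (5 mol %), toluene (0.005 M), 80 °C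
Reagents that add atoms: none
Why: ring-closing metathesis that initiates at the allyl group and closes onto the 1,1-disubstituted enone alkene, a well-used way to benzo-fused cycloheptenes bearing a conjugated acyl group, with ethylene as the only by-product.

Step 7
Reactants: 12 the cycloheptenyl methyl ketone
Product: 14 2-diazo-1-[(5R)-5-(2,4-dimethoxyphenyl)-2,4-dimethoxy-6,9-dihydro-5H-benzo[7]annulen-7-yl]ethan-1-one, via trifluoroacetyl diketone 13 (not isolated)
Conditions: LiHMDS, THF, −78 °C; CF3CO2CH2CF3; then MsN3, Et3N, H2O, MeCN, 23 °C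
Reagents that add atoms: methanesulfonyl azide, CS(=O)(=O)N=[N+]=[N-]
Why: detrifluoroacetylative diazo transfer (kinetic α'-enolate acylation, then diazo transfer with loss of the trifluoroacetyl group), the standard entry to α'-diazo enones where acylation of diazomethane would be spoiled by dipolar cycloaddition.

Step 8
Reactants: 15 acetylene
Product: 17 triisopropylsilyloxyacetylene, via lithium ethynolate 16 (not isolated)
Conditions: n-BuLi, THF, −78 °C; t-BuOOLi (from t-BuOOH and LiHMDS), −78 → −10 °C; then i-Pr3SiOTf, −78 → 0 °C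
Reagents that add atoms: tert-butyl hydroperoxide, CC(C)(C)OO; triisopropylsilyl trifluoromethanesulfonate, CC(C)[Si](OS(=O)(=O)C(F)(F)F)(C(C)C)C(C)C
Why: electrophilic oxygenation of a lithium acetylide by lithium tert-butyl peroxide gives the ynolate, which the bulky silyl triflate should trap on oxygen (ynolate O-silylation).

Step 9
Reactants: 14 the diazo ketone; 17 triisopropylsilyloxyacetylene
Product: 21 (10R)-10-(2,4-dimethoxyphenyl)-7,9-dimethoxy-2-(triisopropylsilyloxy)-10,11-dihydro-5H-dibenzo[a,d][7]annulen-4-ol, via vinylketene 18 (not isolated), via vinylcyclobutenone 19 (not isolated), via dienylketene 20 (not isolated)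
Conditions: hν (300–350 nm, Pyrex), 17 (3 equiv), ClCH2CH2Cl, 23 °C; then 80 °C
Reagents that add atoms: none
Why: Irradiation expels N2 and the cycloheptenyl group migrates (photochemical Wolff rearrangement) to give vinylketene 18, whose ketene C=C adds the silyloxyacetylene in a [2+2] cycloaddition to give 4-vinylcyclobutenone 19. Four-electron electrocyclic opening gives dienylketene 20, which closes ring C by a six-electron electrocyclisation between the ketene carbon and the former ring alkene CH and tautomerises to the phenol, heating completing these last stages. The closest known reaction is the Danheiser benzannulation in its diazo ketone variant with alkoxy- and silyloxyacetylenes, which gives resorcinol monoethers. No stereocentre is formed, and C-10 is remote from every reacting atom. The selectivity needed is the orientation of the [2+2] step, which the polarisation of the ynol ether secures (its nucleophilic CH terminus bonds to the ketene carbonyl carbon). This puts the free OH on C-4 next to the fusion carbon that carries the doubly benzylic C-5 and the silyl ether on C-2, while the cycloheptene C=C becomes the C-4a–C-11a fusion bond.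

Step 10
Reactants: 21 the ring-C phenol
Product: 23 (10R)-10-(2,4-dimethoxyphenyl)-4-hydroxy-7,9-dimethoxy-2-(triisopropylsilyloxy)-10,11-dihydro-5H-dibenzo[a,d][7]annulen-5-one, via benzhydrol 22 (not isolated)
Conditions: DDQ (2.2 equiv), dioxane/H2O 10:1, 0 → 23 °C
Reagents that add atoms: water, O
Why: quinone-mediated benzylic oxidation in which the ortho phenol channels dehydrogenation through an o-quinone methide at C-5, hydration and a second dehydrogenation then giving the hydrogen-bonded o-hydroxy diaryl ketone, whereas the C-10 methine has no such assistance.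

Step 11
Reactants: 23 the o-hydroxy ketone
Product: 24 (10R)-10-(2,4-dimethoxyphenyl)-7,9-dimethoxy-4-(methoxymethoxy)-2-(triisopropylsilyloxy)-10,11-dihydro-5H-dibenzo[a,d][7]annulen-5-one
Conditions: NaH, MOMCl, DMF, 0 °C
Reagents that add atoms: chloromethyl methyl ether, COCCl
Why: Williamson etherification of the chelated phenol with a small acetal group, so that the ketone stays accessible and electrophilic for the ylide and the group falls off later under the acid that closes the furan.

Step 12
Reactants: 24 the protected ketone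
Product: 25 spiro-epoxide of 24 (oxirane spiro-fused at C-5 with its CH2 as the new carbon; both C-5 epimers; C-10 R)
Conditions: Me3S+ I−, n-BuLi, THF, −10 → 23 °C
Reagents that add atoms: trimethylsulfonium iodide, C[S+](C)C.[I-]
Why: Corey–Chaykovsky epoxidation of a diaryl ketone by dimethylsulfonium methylide, the configuration at the spiro carbon being irrelevant because the next step erases it.

Step 13
Reactants: 25 the spiro-epoxide
Product: 26 (5R,10R)-10-(2,4-dimethoxyphenyl)-7,9-dimethoxy-4-(methoxymethoxy)-2-(triisopropylsilyloxy)-10,11-dihydro-5H-dibenzo[a,d][7]annulene-5-carbaldehyde (formyl trans to the C-10 aryl group)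
Conditions: ZnI2 (0.3 equiv), CH2Cl2, 23 °C; then DBU (0.2 equiv), 23 °C
Reagents that add atoms: none
Why: Meinwald rearrangement (Lewis-acid opening to the diarylmethyl cation and 1,2-hydride shift) gives the diarylacetaldehyde, and C-5 is then set under thermodynamic control by base-mediated enolisation, the formyl group being expected to settle trans to the C-10 aryl group because only the trans isomer lets both groups sit pseudoaxial on opposite faces, free of peri strain and of a transannular clash.

Step 14
Reactants: 26 the aldehyde; 27 4-methoxyphenylmagnesium bromide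
Product: 28 (4-methoxyphenyl)[(5R,10R)-10-(2,4-dimethoxyphenyl)-7,9-dimethoxy-4-(methoxymethoxy)-2-(triisopropylsilyloxy)-10,11-dihydro-5H-dibenzo[a,d][7]annulen-5-yl]methanol (both carbinol epimers)
Conditions: THF, −78 → 0 °C
Reagents that add atoms: none
Why: Grignard 1,2-addition to the aldehyde, the carbinol centre being formed as a mixture that does not matter because it is ionised in the next step.

Step 15
Reactants: 28 the carbinol
Product: 30 silyl ether of the first dihydrofuran (trans-2'-(4-methoxyphenyl)dihydrofuran closed from the C-4 oxygen to C-5; 2'R, 5R, 10R; i-Pr3SiO on C-2), via phenol diol 29 (not isolated)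
Conditions: HCl (3 M aq.), MeOH/THF, 45 °C
Reagents that add atoms: none
Why: acid removes the methoxymethyl acetal and ionises the 4-methoxybenzylic alcohol, and the adjacent phenol captures the cation in a five-membered ring closure (SN1 etherification) that is reversible and should therefore place the C-2' aryl group trans to the C-5 substituent, the aryl silyl ether being expected to survive.

Step 16
Reactants: 30 the silyl ether
Product: 31 phenol of the first dihydrofuran (as 30 with free OH on C-2)
Conditions: TBAF, THF, 0 °C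
Reagents that add atoms: none
Why: fluoride cleavage of the aryl silyl ether frees the one phenol that will direct the next C–C bond formation.

Step 17
Reactants: 31 the phenol
Product: 32 salicylaldehyde (as 31 with CHO on C-1, ortho to the C-2 OH)
Conditions: MgCl2, Et3N, (CH2O)n, THF, 70 °C
Reagents that add atoms: paraformaldehyde (formaldehyde units), C=O
Why: Casnati–Skattebøl ortho-formylation through the magnesium phenoxide, which reacts only ortho to the free phenol and should prefer C-1 (para to the furan oxygen on C-4) over C-3 between the two oxygens, leaving the other electron-rich rings alone.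

Step 18
Reactants: 32 the salicylaldehyde; 33 4-methoxybenzyl chloride
Product: 34 4-methoxybenzyl ether of 32 (ArCH2O on C-2, CHO on C-1)
Conditions: K2CO3, DMF, 40 °C
Reagents that add atoms: none
Why: Williamson etherification installs the benzylic CH2 that will become C-2'' of the second dihydrofuran.

Step 19
Reactants: 34 the aldehyde; 35 3,5-dimethoxyphenylmagnesium chloride
Product: 36 diarylmethanol (as 34 with CH(OH)(3,5-dimethoxyphenyl) on C-1; both carbinol epimers)
Conditions: THF, 0 °C
Reagents that add atoms: none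
Why: Grignard addition to the aldehyde, the new carbinol centre being removed by the following oxidation.

Step 20
Reactants: 36 the diarylmethanol
Product: 37 diaryl ketone (as 34 with C(=O)(3,5-dimethoxyphenyl) on C-1)
Conditions: Dess–Martin periodinane, CH2Cl2, 23 °C
Reagents that add atoms: none
Why: Dess–Martin oxidation of a benzhydrol, mild enough for the electron-rich rings and the benzylic ethers.

Step 21
Reactants: 37 the diaryl ketone
Product: 38 hydrazone of 37 (C=N–NH2 on the carbon attached to C-1)
Conditions: N2H4·H2O, AcOH (cat.), EtOH, 80 °C (sealed tube)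
Reagents that add atoms: hydrazine (as hydrate), NN
Why: hydrazone condensation, for which the small, strongly nucleophilic hydrazine and heat are chosen because the ketone is flanked by two ortho substituents.

Step 22
Reactants: 38 the hydrazone
Product: 40 cis octamethyl ether (second dihydrofuran closed with the 2''-(4-methoxyphenyl) and 3''-(3,5-dimethoxyphenyl) groups cis; 2''S, 3''R; all other centres as in 31), via diaryldiazomethane 39 (not isolated)
Conditions: MnO2, CH2Cl2, 0 °C; then Rh2(R-PTAD)4 (1 mol %; PTAD = 1-adamantyl(N-phthalimido)acetate), 0 °C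
Reagents that add atoms: none
Why: oxidation of the hydrazone gives the diaryldiazomethane, and the dirhodium carboxylate turns it into a donor/donor carbene that inserts into the neighbouring ArCH2–O C–H bond (intramolecular 1,5 C–H insertion closing the five-membered ring), the chiral catalyst rather than the remote stereocentres being expected to fix C-3'' (R is required, and Rh2(S-PTAD)4 is taken if the sense proves opposite) while the concerted insertion places the two aryl groups cis.

Step 23
Reactants: 40 the cis octamethyl ether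
Product: 41 octamethyl ether of the target (both dihydrofurans trans; all five stereocentres R)
Conditions: CF3CO2H, CH2Cl2, 0 °C
Reagents that add atoms: none
Why: acid-mediated epimerisation at C-2'' through reversible ionisation of the benzylic C–O bond to the 4-methoxybenzylic cation, which should reclose to the more stable trans isomer without touching C-3''.

Step 24
Reactants: 41 the octamethyl ether
Product: 42 CNP0154047.1 (target)
Conditions: BBr3 (excess), CH2Cl2, −78 → 23 °C; then H2O
Reagents that add atoms: none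
Why: Lewis-acid cleavage of all eight aryl methyl ethers (global demethylation), tolerable because both dihydrofurans are already the thermodynamic trans isomers, so any reversible C–O ionisation should return the same configuration.

**Compound list**

1 | 2-bromo-4,6-dimethoxybenzaldehyde | COc1cc(Br)c(C=O)c(OC)c1 | starting material
2 | allylboronic acid pinacol ester | C=CCB1OC(C)(C)C(C)(C)O1 | starting material
3 | 2-allyl-4,6-dimethoxybenzaldehyde | C=CCc1cc(OC)cc(OC)c1C=O | intermediate
4 | 1-(triphenylphosphoranylidene)propan-2-one | CC(=O)C=P(c1ccccc1)(c1ccccc1)c1ccccc1 | starting material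
5 | (E)-4-(2-allyl-4,6-dimethoxyphenyl)but-3-en-2-one | CC(=O)/C=C/c1c(CC=C)cc(OC)cc1OC | intermediate
6 | 2,4-dimethoxyphenylboronic acid | COc1ccc(B(O)O)c(OC)c1 | starting material
7 | (R)-4-(2-allyl-4,6-dimethoxyphenyl)-4-(2,4-dimethoxyphenyl)butan-2-one | CC(=O)C[C@H](c1ccc(OC)cc1OC)c1c(CC=C)cc(OC)cc1OC | intermediate
8 | (R)-4-(2-allyl-4,6-dimethoxyphenyl)-4-(2,4-dimethoxyphenyl)but-1-en-2-yl trifluoromethanesulfonate | C=C(OS(=O)(=O)C(F)(F)F)C[C@H](c1ccc(OC)cc1OC)c1c(CC=C)cc(OC)cc1OC | intermediate
9 | tributyl(1-ethoxyvinyl)stannane | CCCC[Sn](CCCC)(CCCC)C(=C)OCC | starting material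
10 | (R)-2-ethoxy-3-[2-(2-allyl-4,6-dimethoxyphenyl)-2-(2,4-dimethoxyphenyl)ethyl]buta-1,3-diene | C=C(OCC)C(=C)C[C@H](c1ccc(OC)cc1OC)c1c(CC=C)cc(OC)cc1OC | intermediate (not isolated)
11 | (R)-3-[2-(2-allyl-4,6-dimethoxyphenyl)-2-(2,4-dimethoxyphenyl)ethyl]but-3-en-2-one | CC(=O)C(=C)C[C@H](c1ccc(OC)cc1OC)c1c(CC=C)cc(OC)cc1OC | intermediate
12 | 1-[(5R)-5-(2,4-dimethoxyphenyl)-2,4-dimethoxy-6,9-dihydro-5H-benzo[7]annulen-7-yl]ethan-1-one | CC(=O)C1=CCc2cc(OC)cc(OC)c2[C@@H](c2ccc(OC)cc2OC)C1 | intermediate
13 | 1-[(5R)-5-(2,4-dimethoxyphenyl)-2,4-dimethoxy-6,9-dihydro-5H-benzo[7]annulen-7-yl]-4,4,4-trifluorobutane-1,3-dione | O=C(CC(=O)C(F)(F)F)C1=CCc2cc(OC)cc(OC)c2[C@@H](c2ccc(OC)cc2OC)C1 | intermediate (not isolated)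
14 | 2-diazo-1-[(5R)-5-(2,4-dimethoxyphenyl)-2,4-dimethoxy-6,9-dihydro-5H-benzo[7]annulen-7-yl]ethan-1-one | [N-]=[N+]=CC(=O)C1=CCc2cc(OC)cc(OC)c2[C@@H](c2ccc(OC)cc2OC)C1 | intermediate
15 | acetylene | C#C | starting material
16 | lithium ethynolate | [Li+].[O-]C#C | intermediate (not isolated)
17 | triisopropylsilyloxyacetylene | C#CO[Si](C(C)C)(C(C)C)C(C)C | intermediate
18 | 2-[(5R)-5-(2,4-dimethoxyphenyl)-2,4-dimethoxy-6,9-dihydro-5H-benzo[7]annulen-7-yl]ethen-1-one (vinylketene) | O=C=CC1=CCc2cc(OC)cc(OC)c2[C@@H](c2ccc(OC)cc2OC)C1 | intermediate (not isolated)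
19 | 4-[(5R)-5-(2,4-dimethoxyphenyl)-2,4-dimethoxy-6,9-dihydro-5H-benzo[7]annulen-7-yl]-3-(triisopropylsilyloxy)cyclobut-2-en-1-one (C-4 epimers) | O=C1C=C(O[Si](C(C)C)(C(C)C)C(C)C)C1C1=CCc2cc(OC)cc(OC)c2[C@@H](c2ccc(OC)cc2OC)C1 | intermediate (not isolated)
20 | 4-[(5R)-5-(2,4-dimethoxyphenyl)-2,4-dimethoxy-6,9-dihydro-5H-benzo[7]annulen-7-yl]-3-(triisopropylsilyloxy)buta-1,3-dien-1-one, ketene carbon cis to the cycloheptenyl group | O=C=C/C(O[Si](C(C)C)(C(C)C)C(C)C)=C\C1=CCc2cc(OC)cc(OC)c2[C@@H](c2ccc(OC)cc2OC)C1 | intermediate (not isolated)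
21 | (10R)-10-(2,4-dimethoxyphenyl)-7,9-dimethoxy-2-(triisopropylsilyloxy)-10,11-dihydro-5H-dibenzo[a,d][7]annulen-4-ol | Oc1cc(O[Si](C(C)C)(C(C)C)C(C)C)cc2c1Cc1cc(OC)cc(OC)c1[C@@H](c1ccc(OC)cc1OC)C2 | intermediate
22 | (10R)-10-(2,4-dimethoxyphenyl)-7,9-dimethoxy-2-(triisopropylsilyloxy)-10,11-dihydro-5H-dibenzo[a,d][7]annulene-4,5-diol (C-5 epimers) | Oc1cc(O[Si](C(C)C)(C(C)C)C(C)C)cc2c1C(O)c1cc(OC)cc(OC)c1[C@@H](c1ccc(OC)cc1OC)C2 | intermediate (not isolated)
23 | (10R)-10-(2,4-dimethoxyphenyl)-4-hydroxy-7,9-dimethoxy-2-(triisopropylsilyloxy)-10,11-dihydro-5H-dibenzo[a,d][7]annulen-5-one | Oc1cc(O[Si](C(C)C)(C(C)C)C(C)C)cc2c1C(=O)c1cc(OC)cc(OC)c1[C@@H](c1ccc(OC)cc1OC)C2 | intermediate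
24 | (10R)-10-(2,4-dimethoxyphenyl)-7,9-dimethoxy-4-(methoxymethoxy)-2-(triisopropylsilyloxy)-10,11-dihydro-5H-dibenzo[a,d][7]annulen-5-one | COCOc1cc(O[Si](C(C)C)(C(C)C)C(C)C)cc2c1C(=O)c1cc(OC)cc(OC)c1[C@@H](c1ccc(OC)cc1OC)C2 | intermediate
25 | spiro-epoxide of 24 (oxirane at C-5, both C-5 epimers, C-10 R) | COCOc1cc(O[Si](C(C)C)(C(C)C)C(C)C)cc2c1C1(CO1)c1cc(OC)cc(OC)c1[C@@H](c1ccc(OC)cc1OC)C2 | intermediate
26 | (5R,10R)-10-(2,4-dimethoxyphenyl)-7,9-dimethoxy-4-(methoxymethoxy)-2-(triisopropylsilyloxy)-10,11-dihydro-5H-dibenzo[a,d][7]annulene-5-carbaldehyde | COCOc1cc(O[Si](C(C)C)(C(C)C)C(C)C)cc2c1[C@H](C=O)c1cc(OC)cc(OC)c1[C@@H](c1ccc(OC)cc1OC)C2 | intermediate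
27 | 4-methoxyphenylmagnesium bromide | COc1ccc([Mg]Br)cc1 | starting material
28 | (4-methoxyphenyl)[(5R,10R)-10-(2,4-dimethoxyphenyl)-7,9-dimethoxy-4-(methoxymethoxy)-2-(triisopropylsilyloxy)-10,11-dihydro-5H-dibenzo[a,d][7]annulen-5-yl]methanol (carbinol epimers) | COCOc1cc(O[Si](C(C)C)(C(C)C)C(C)C)cc2c1[C@H](C(O)c1ccc(OC)cc1)c1cc(OC)cc(OC)c1[C@@H](c1ccc(OC)cc1OC)C2 | intermediate
29 | as 28 with free OH on C-4 (phenol diol, carbinol epimers) | Oc1cc(O[Si](C(C)C)(C(C)C)C(C)C)cc2c1[C@H](C(O)c1ccc(OC)cc1)c1cc(OC)cc(OC)c1[C@@H](c1ccc(OC)cc1OC)C2 | intermediate (not isolated)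
30 | first dihydrofuran, silyl ether: trans-2'-(4-methoxyphenyl)dihydrofuran from the C-4 oxygen to C-5 (2'R, 5R), C-10 R 2,4-dimethoxyphenyl, OMe on C-7 and C-9, i-Pr3SiO on C-2 | CC(C)[Si](Oc1cc2c3c(c1)C[C@H](c1ccc(OC)cc1OC)c1c(OC)cc(OC)cc1[C@H]3[C@H](c1ccc(OC)cc1)O2)(C(C)C)C(C)C | intermediate
31 | as 30 with free OH on C-2 | Oc1cc2c3c(c1)C[C@H](c1ccc(OC)cc1OC)c1c(OC)cc(OC)cc1[C@H]3[C@H](c1ccc(OC)cc1)O2 | intermediate
32 | as 31 with CHO on C-1 (salicylaldehyde) | Oc1cc2c3c(c1C=O)C[C@H](c1ccc(OC)cc1OC)c1c(OC)cc(OC)cc1[C@H]3[C@H](c1ccc(OC)cc1)O2 | intermediate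
33 | 4-methoxybenzyl chloride | COc1ccc(CCl)cc1 | starting material
34 | as 32 with the C-2 oxygen as its 4-methoxybenzyl ether | COc1ccc(COc2cc3c4c(c2C=O)C[C@H](c2ccc(OC)cc2OC)c2c(OC)cc(OC)cc2[C@H]4[C@H](c2ccc(OC)cc2)O3)cc1 | intermediate
35 | 3,5-dimethoxyphenylmagnesium chloride | COc1cc(OC)cc([Mg]Cl)c1 | starting material
36 | as 34 with CH(OH)(3,5-dimethoxyphenyl) on C-1 (carbinol epimers) | COc1ccc(COc2cc3c4c(c2C(O)c2cc(OC)cc(OC)c2)C[C@H](c2ccc(OC)cc2OC)c2c(OC)cc(OC)cc2[C@H]4[C@H](c2ccc(OC)cc2)O3)cc1 | intermediate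
37 | as 34 with C(=O)(3,5-dimethoxyphenyl) on C-1 | COc1ccc(COc2cc3c4c(c2C(=O)c2cc(OC)cc(OC)c2)C[C@H](c2ccc(OC)cc2OC)c2c(OC)cc(OC)cc2[C@H]4[C@H](c2ccc(OC)cc2)O3)cc1 | intermediate
38 | hydrazone of 37 | COc1ccc(COc2cc3c4c(c2C(=NN)c2cc(OC)cc(OC)c2)C[C@H](c2ccc(OC)cc2OC)c2c(OC)cc(OC)cc2[C@H]4[C@H](c2ccc(OC)cc2)O3)cc1 | intermediate
39 | diaryldiazomethane from 38 | COc1ccc(COc2cc3c4c(c2C(=[N+]=[N-])c2cc(OC)cc(OC)c2)C[C@H](c2ccc(OC)cc2OC)c2c(OC)cc(OC)cc2[C@H]4[C@H](c2ccc(OC)cc2)O3)cc1 | intermediate (not isolated)
40 | octamethyl ether with the second dihydrofuran cis (2''S, 3''R; 2'R, 5R, 10R) | COc1ccc([C@H]2Oc3cc4c5c(c3[C@H]2c2cc(OC)cc(OC)c2)C[C@H](c2ccc(OC)cc2OC)c2c(OC)cc(OC)cc2[C@H]5[C@H](c2ccc(OC)cc2)O4)cc1 | intermediate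
41 | octamethyl ether of the target (2''R, 3''R; 2'R, 5R, 10R) | COc1ccc([C@@H]2Oc3cc4c5c(c3[C@H]2c2cc(OC)cc(OC)c2)C[C@H](c2ccc(OC)cc2OC)c2c(OC)cc(OC)cc2[C@H]5[C@H](c2ccc(OC)cc2)O4)cc1 | intermediate
42 | CNP0154047.1 (all five stereocentres R) | Oc1ccc([C@@H]2Oc3cc4c5c(c3[C@H]2c2cc(O)cc(O)c2)C[C@H](c2ccc(O)cc2O)c2c(O)cc(O)cc2[C@H]5[C@H](c2ccc(O)cc2)O4)cc1 | target

**Step count and risks**

Total steps: 24. Longest linear sequence: 23 steps (steps 1–7 and 9–24, from aldehyde 1); step 8 is a one-step side branch.

Most likely to fail: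

1. Step 22 (with its precursor step 21). The doubly ortho-substituted ketone may condense slowly with hydrazine, the diazo compound may dimerise to the azine, or the facial selectivity at C-3'' may be governed by the chiral tricycle and not by the catalyst. Fallback (one-carbon homologation instead of carbene insertion): ketone 37 is treated with dimethylsulfonium methylide to give spiro-epoxide F5, ZnI2 rearranges this to diarylacetaldehyde F6, and Grignard reagent 27 adds to give carbinol F7. CF3CO2H with anisole then removes the 4-methoxybenzyl ether and closes the trans dihydrofuran through the 4-methoxybenzylic cation, giving 41 together with its diastereomer F8, in which both new centres are inverted. This path gives up catalyst control, so the two trans isomers would have to be separated; it rejoins the route at 41.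

2. Step 13. The equilibrium at C-5 may not favour the trans aldehyde strongly enough, or material may be held as the conjugated enol. Fallback (kinetic C–C bond formation at C-5 instead of equilibration): ketone 23 is reduced with NaBH4 to benzhydrol 22, and p-toluenesulfinic acid converts this into sulfone F3. Cs2CO3 with (4-methoxybenzyl)dimethylsulfonium tetrafluoroborate then releases o-quinone methide F4 and the benzylic sulfonium ylide; the ylide should add to C-5 from the face away from the C-10 aryl group and is displaced by the phenoxide (formal [4+1] annulation, trans-selective). This gives 30 directly and replaces steps 11 to 15.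

3. Step 9. The ketene may be intercepted by the phenolic product (aryl ester formation), the electron-rich arenes may undergo competing photochemistry, or the cyclobutenone may open incompletely. Fallback (thermal generation of the same vinylketene, photochemistry removed from the annulation): 14 is rearranged with AgO2CPh and Et3N in aqueous THF to the homologous acid F1, and oxalyl chloride gives acid chloride F2. Slow addition of Et3N to F2 and 17 in toluene at 80 °C forms vinylketene 18 by dehydrochlorination in the dark, and 18 follows the same cycloaddition and electrocyclisation sequence to 21.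

Further compounds
F1 | step 9 | 2-[(5R)-5-(2,4-dimethoxyphenyl)-2,4-dimethoxy-6,9-dihydro-5H-benzo[7]annulen-7-yl]acetic acid | OC(=O)CC1=CCc2cc(OC)cc(OC)c2[C@@H](c2ccc(OC)cc2OC)C1
F2 | step 9 | 2-[(5R)-5-(2,4-dimethoxyphenyl)-2,4-dimethoxy-6,9-dihydro-5H-benzo[7]annulen-7-yl]acetyl chloride | ClC(=O)CC1=CCc2cc(OC)cc(OC)c2[C@@H](c2ccc(OC)cc2OC)C1
F3 | step 13 | (10R)-10-(2,4-dimethoxyphenyl)-7,9-dimethoxy-5-(p-tolylsulfonyl)-2-(triisopropylsilyloxy)-10,11-dihydro-5H-dibenzo[a,d][7]annulen-4-ol (C-5 epimers) | Oc1cc(O[Si](C(C)C)(C(C)C)C(C)C)cc2c1C(S(=O)(=O)c1ccc(C)cc1)c1cc(OC)cc(OC)c1[C@@H](c1ccc(OC)cc1OC)C2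
F4 | step 13 | o-quinone methide of 22 (C-4 carbonyl, C-4a=C-5 double bond, C-10 R) | O=C1C=C(O[Si](C(C)C)(C(C)C)C(C)C)C=C2C1=Cc1cc(OC)cc(OC)c1[C@@H](c1ccc(OC)cc1OC)C2
F5 | step 22 | spiro-epoxide of 37 (oxirane on the former carbonyl carbon, both epimers) | COc1ccc(COc2cc3c4c(c2C2(CO2)c2cc(OC)cc(OC)c2)C[C@H](c2ccc(OC)cc2OC)c2c(OC)cc(OC)cc2[C@H]4[C@H](c2ccc(OC)cc2)O3)cc1
F6 | step 22 | diarylacetaldehyde from F5 (CH(CHO)(3,5-dimethoxyphenyl) on C-1, both epimers) | COc1ccc(COc2cc3c4c(c2C(C=O)c2cc(OC)cc(OC)c2)C[C@H](c2ccc(OC)cc2OC)c2c(OC)cc(OC)cc2[C@H]4[C@H](c2ccc(OC)cc2)O3)cc1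
F7 | step 22 | carbinol from F6 and 27 (CH(3,5-dimethoxyphenyl)CH(OH)(4-methoxyphenyl) on C-1, all epimers) | COc1ccc(COc2cc3c4c(c2C(C(O)c2ccc(OC)cc2)c2cc(OC)cc(OC)c2)C[C@H](c2ccc(OC)cc2OC)c2c(OC)cc(OC)cc2[C@H]4[C@H](c2ccc(OC)cc2)O3)cc1
F8 | step 22 | diastereomer of 41 with the second dihydrofuran trans but 2''S, 3''S | COc1ccc([C@H]2Oc3cc4c5c(c3[C@@H]2c2cc(OC)cc(OC)c2)C[C@H](c2ccc(OC)cc2OC)c2c(OC)cc(OC)cc2[C@H]5[C@H](c2ccc(OC)cc2)O4)cc1
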